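Readings and results come from a simulation from invented constants, and the scatter is random.

In a one-step world the row is simple: product climbs with the charge of starting complex and levels off where the incoming ligand is used up. This flask is a ladder instead, and each complex with three exchanged costs 3 incoming ligands. The scale therefore has a natural zero, the break-even charge of 14.2 mM: the charge of starting complex that the ligand present can carry through exactly 3 exchanges each.

in all of them: incoming ligand 42.5 mM

| run | starting complex | remark | time |
|---|---|---|---|
| oak | 1.3 mM | run made earlier |  |
| cedar | 100 mM | run made earlier |  |
| autumn | 2.0 mM |  | 80 min |
| dusk | 6.0 mM |  | 80 min |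
| winter | 15 mM |  | 80 min |
| noon | 50 mM |  | 80 min |
| spring | 150 mM |  | 80 min |

| oak: time / min | oak: complex with three exchanged / % | cedar: time / min | cedar: complex with three exchanged / % |
|---|---|---|---|
| 20.0 | 4.0 | 10.0 | 0.8 |
| 40.0 | 12.0 | 30.0 | 0 |
| 60.0 | 18.9 | 50.0 | 0 |
| 80.0 | 26.0 | 80.0 | 0 |

(readings scatter by 0.5 percentage points)

- the earlier runs were read with a standard deviation of 0.5 percentage points
- what may be going on: starting complex + incoming ligand -> leaving ligand + complex with one exchanged; complex with one exchanged + incoming ligand -> leaving ligand + complex with two exchanged; complex with two exchanged + incoming ligand -> leaving ligand + complex with three exchanged; complex with three exchanged + incoming ligand <-> leaving ligand + complex with four exchanged; starting complex <-> dormant form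
- "hardly changes" means that all values lie within two and a half points (for a concentration: within two and a half percent of the largest)

- [complex with three exchanged] at the end for autumn, dusk, winter, noon, spring, in this order
- how that number moves from the first to the last of them (rises all the way / falls all the way / falls, then rises / hardly changes / rises, then falls)

Two extremes bracket the row. In oak, with 32.7 ligands per complex, the incoming ligand stands in large excess, a pseudo-first-order world, and 26.0 % of the charge is read as complex with three exchanged at 80.0 min. Carried over as a share, that gives 0.520 mM for autumn, and in this extreme [complex with three exchanged] grows with the charge. In cedar, with 0.425 ligands per complex, the incoming ligand is the limiting reagent, too short even for one exchange each, and the reading at 80.0 min is 0 %, against a scatter of 0.5 percentage points. The real row must climb along the first extreme and drop towards the second, so the reckoning here puts the turn near 14.2 mM. Winter, at 15 mM, stands beside that charge; the oak share at the break-even charge gives a height near 3.68 mM, and noon and spring are expected low.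

The forecast gives 0.51 mM, 1.3 mM, 2.3 mM, 1.5 mM and 0.3 mM, shape rises, then falls, holding that with complex in excess “the fast first step consumes the ligand”, and its peak stands lower than this reckoning.

The flasks give 0.629 mM, 2.44 mM, 3.85 mM, 0.497 mM and 0.0523 mM: rises, then falls.

    starting complex + incoming ligand → leaving ligand + complex with one exchanged (k = 4.28 L mol⁻¹ min⁻¹)
    complex with one exchanged + incoming ligand → leaving ligand + complex with two exchanged (k = 4.10 L mol⁻¹ min⁻¹)
    complex with two exchanged + incoming ligand → leaving ligand + complex with three exchanged (k = 0.394 L mol⁻¹ min⁻¹)
    complex with three exchanged + incoming ligand ⇌ leaving ligand + complex with four exchanged (K = 0.150, k = 40.4 L mol⁻¹ min⁻¹)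
    starting complex ⇌ dormant form (K = 0.520, k = 0.0435 min⁻¹)

The row turns at 13 mM, a little below the break-even charge of 14.2 mM. In autumn, by the forward step alone at charged concentrations, complex with two exchanged has a half-life of 41 min, ten times the 3.8 min of starting complex. Spring was charged at ten times the break-even charge; there, at 80.0 min, 0 % of the incoming ligand remains, complex with one exchanged holds 21.2 % of the charge, complex with two exchanged 3.50 %, and complex with three exchanged 0.0349 %.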